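The plan rests on forming both carbocycle carbon–halogen bonds, C5'–Br and C4'–Cl, in one operation from a single chiral-pool centre (C1'). The feature exploited is that these halogens are trans-diequatorial on the cyclohexane ring, with C5'–Br cis to the pyran-bearing C1'. Alkene bromochlorination should not deliver that arrangement. The precursor is diaxial bromohydrin 4 (tertiary C4'–Br antiperiplanar to the C5' hydroxyl), made from the cis-oxide of (S)-limonene. Neutral O-activation sends bromine to C5' through a bromonium ion on the C1' face, and chloride then enters C4' from the opposite face. The oxane ring (O1, C2–C6) is afterwards grown from the isopropenyl group and closed by gold catalysis.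

Key step: step 4

Labels: oxane O1, C2 (=CH2), C3 (OH), C4, C5 (Br), C6 (CMe2). Carbocycle C1' (on C3), C2', C3', C4' (Cl, Me), C5' (Br), C6'. "Upper face" is the carbocycle face that carries the C1' side chain.

Remark on the chemistry: the (3R,5R) configuration of the target requires D-(−)-tartrate in step 6 and the L-fructose-derived (ent) Shi ketone in step 10. Bromohydrin 4 is base-labile and is taken on without storage.

Assumption: the ent-Shi ketone (a catalyst) and the Grignard solution 10 are bought as catalogue items.

Step 1
Reactants: 1 (S)-(−)-limonene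
Product: 2 (4S)-limonene 1,2-oxide (cis/trans mixture)
Conditions: mCPBA (1.0 equiv), CH2Cl2, 0 °C
Reagents that add atoms: 3-chloroperbenzoic acid (mCPBA), O=C(OO)c1cccc(Cl)c1
Why: Prilezhaev epoxidation, in which one equivalent of peracid should oxidise the electron-richer trisubstituted ring alkene before the 1,1-disubstituted side-chain alkene, with little facial bias, so both epoxide diastereomers form.

Step 2
Reactants: 2 (4S)-limonene 1,2-oxide (cis/trans mixture)
Product: 3 cis-(S)-limonene oxide (oxygen on the lower face)
Conditions: pyrrolidine (0.6 equiv), H2O, reflux; pentane extraction, distillation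
Reagents that add atoms: none
Why: Kinetic separation by aminolysis under the Fürst–Plattner rule, because only the trans-oxide can open diaxially at secondary C5' whereas the cis-oxide would have to be attacked at tertiary C4', so the cis-oxide should survive and its C4'/C5' configuration is thereby selected.

Step 3
Reactants: 3 cis-(S)-limonene oxide
Product: 4 (1R,2R,5S)-2-bromo-2-methyl-5-(prop-1-en-2-yl)cyclohexan-1-ol
Conditions: 48% aq. HBr (1.05 equiv), Et2O, −15 °C, short contact; cold aqueous wash, used at once
Reagents that add atoms: hydrogen bromide, Br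
Why: Acid-mediated epoxide opening, in which the Markovnikov preference for tertiary C4' and the diaxial rule coincide for the cis-oxide, so bromide should enter C4' with inversion on the upper face and leave an axial C5' hydroxyl, while brief cold aqueous acid spares the isopropenyl group.

Step 4
Reactants: 4 (1R,2R,5S)-2-bromo-2-methyl-5-(prop-1-en-2-yl)cyclohexan-1-ol
Product: 7 (1S,2S,4S)-2-bromo-1-chloro-1-methyl-4-(prop-1-en-2-yl)cyclohexane, via alkoxyiminium chloride 5 (not isolated), via bromonium chloride 6 (not isolated)
Conditions: 1-chloro-N,N,2-trimethylprop-1-en-1-amine (1.2 equiv), 4 Å MS, CH2Cl2, −20 °C → rt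
Reagents that add atoms: 1-chloro-N,N,2-trimethylprop-1-en-1-amine, CC(C)=C(Cl)N(C)C
Why: Proposed new method: the hydroxyl group adds to the α-chloroenamine to give alkoxyiminium chloride 5, whose axial C5'–O bond lies antiperiplanar to the axial C4'–Br bond, so the neutral amide departs under anchimeric assistance and only bromonium ion 6, bridged on the upper face, can arise. Its own chloride counter-ion then opens 6 at C4' from the lower face, which creates the C5'–Br and C4'–Cl bonds, turns both halogens equatorial and the methyl group axial, and closes no ring. The closest known reaction types are the neutral alcohol-to-chloride exchange with α-chloroenamines, 1,2-bromine migration during deoxyhalogenation of β-bromo alcohols, and the diaxial-to-diequatorial interchange of vicinal dihalides. C5' is fixed by inversion at the activated carbinol carbon (bromine arrives anti to oxygen) and C4' by a second inversion (chloride arrives anti to bromine), so both configurations are relayed from the epoxide of 3 and, through it, from C1'. The selectivity needed is chloride attack at C4' instead of C5'; it should be secured by the longer, more cationic tertiary C4'–Br bond of 6 and by the flexible half-chair, which can reach an antiperiplanar opening at C4' by tipping the isopropenyl group pseudo-axial. Acid-, base-, phosphine- and silver-free conditions keep HCl off the isopropenyl group, prevent 4 from closing back to 3 and avoid reductive loss of Br+, while collapse of the ion pair should outrun Br+ transfer to the side-chain alkene.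

Step 5
Reactants: 7 (1S,2S,4S)-2-bromo-1-chloro-1-methyl-4-(prop-1-en-2-yl)cyclohexane
Product: 8 2-[(1S,3S,4S)-3-bromo-4-chloro-4-methylcyclohexyl]prop-2-en-1-ol
Conditions: SeO2 (cat.), t-BuOOH, salicylic acid (cat.), CH2Cl2, rt
Reagents that add atoms: tert-butyl hydroperoxide (oxygen relayed through catalytic SeO2), CC(C)(C)OO
Why: Catalytic selenium dioxide allylic hydroxylation (ene reaction, then [2,3]-shift), which on an isopropenyl group prefers the methyl C–H bonds over the hindered methine C1'–H and leaves the alkyl halides and all stereocentres untouched.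

Step 6
Reactants: 8 2-[(1S,3S,4S)-3-bromo-4-chloro-4-methylcyclohexyl]prop-2-en-1-ol
Product: 9 [(2R)-2-[(1S,3S,4S)-3-bromo-4-chloro-4-methylcyclohexyl]oxiran-2-yl]methanol
Conditions: Ti(OiPr)4 (10 mol%), D-(−)-DIPT (12 mol%), t-BuOOH, 4 Å MS, CH2Cl2, −20 °C
Reagents that add atoms: tert-butyl hydroperoxide, CC(C)(C)OO
Why: Katsuki–Sharpless asymmetric epoxidation of a 2-substituted allylic alcohol, in which reagent control by D-(−)-tartrate delivers oxygen to the face that makes the quaternary carbon (future C3) R, the locally near-symmetric C1' exerting little substrate bias.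

Step 7
Reactants: 9 [(2R)-2-[(1S,3S,4S)-3-bromo-4-chloro-4-methylcyclohexyl]oxiran-2-yl]methanol; 10 2-methylprop-1-en-1-ylmagnesium bromide
Product: 11 (2R)-2-[(1S,3S,4S)-3-bromo-4-chloro-4-methylcyclohexyl]-5-methylhex-4-ene-1,2-diol
Conditions: 10 (3 equiv), CuI (15 mol%), THF, −40 → −15 °C; aqueous quench
Reagents that add atoms: none
Why: Copper-catalysed Grignard opening of a 2,2-disubstituted epoxide at its unhindered CH2 terminus (SN2, C3–O untouched, so C3 stays R), fast at low temperature where the hindered equatorial C5'–Br and tertiary C4'–Cl, which are gauche and so not aligned for reductive elimination, should not react.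

Step 8
Reactants: 11 (2R)-2-[(1S,3S,4S)-3-bromo-4-chloro-4-methylcyclohexyl]-5-methylhex-4-ene-1,2-diol
Product: 12 (2R)-2-[(1S,3S,4S)-3-bromo-4-chloro-4-methylcyclohexyl]-2-hydroxy-5-methylhex-4-enal
Conditions: IBX (1.3 equiv), DMSO–THF, rt
Reagents that add atoms: none
Why: IBX oxidation, which takes the primary alcohol of a 1,2-diol to the α-hydroxy aldehyde without glycol cleavage and cannot affect the tertiary alcohol or the non-enolisable C3 centre.

Step 9
Reactants: 12 (2R)-2-[(1S,3S,4S)-3-bromo-4-chloro-4-methylcyclohexyl]-2-hydroxy-5-methylhex-4-enal; 13 dimethyl (1-diazo-2-oxopropyl)phosphonate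
Product: 15 (3R)-3-[(1S,3S,4S)-3-bromo-4-chloro-4-methylcyclohexyl]-6-methylhept-5-en-1-yn-3-ol, via dimethyl (diazomethyl)phosphonate 14 (not isolated)
Conditions: K2CO3 (2 equiv), MeOH, 0 °C → rt
Reagents that add atoms: none
Why: Ohira–Bestmann (Seyferth–Gilbert) homologation, in which methanolysis of 13 gives 14 and this converts the non-enolisable aldehyde into the terminal alkyne under mild carbonate conditions that the diequatorial ring halides, which lack antiperiplanar ring hydrogens, should tolerate.

Step 10
Reactants: 15 (3R)-3-[(1S,3S,4S)-3-bromo-4-chloro-4-methylcyclohexyl]-6-methylhept-5-en-1-yn-3-ol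
Product: 16 (2R)-2-[(1S,3S,4S)-3-bromo-4-chloro-4-methylcyclohexyl]-1-[(2S)-3,3-dimethyloxiran-2-yl]but-3-yn-2-ol
Conditions: ent-Shi ketone (30 mol%), Oxone, K2CO3, Bu4NHSO4 (cat.), MeCN–DMM/aq. borate–EDTA buffer (pH ca. 10.5), 0 °C
Reagents that add atoms: potassium peroxymonosulfate (Oxone), [K+].[O-]S(=O)(=O)OO
Why: Shi asymmetric epoxidation, in which the dioxirane of the L-fructose-derived ketone attacks the only alkene (trisubstituted) through the spiro transition state on the face that makes C5 S under reagent control, the terminal alkyne being inert.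

Step 11
Reactants: 16 (2R)-2-[(1S,3S,4S)-3-bromo-4-chloro-4-methylcyclohexyl]-1-[(2S)-3,3-dimethyloxiran-2-yl]but-3-yn-2-ol
Product: 17 (3R,5R)-5-bromo-3-[(1S,3S,4S)-3-bromo-4-chloro-4-methylcyclohexyl]-6-methylhept-1-yne-3,6-diol
Conditions: LiBr (5 equiv), AcOH (2 equiv), THF, 0 °C → rt
Reagents that add atoms: lithium bromide, [Li+].[Br-]
Why: Lithium halide/acetic acid epoxide opening (SN2), in which bromide-rich, only weakly acidic conditions should direct bromide to the less substituted C5 with inversion, giving the (5R)-bromide and the C6 tertiary alcohol, while any tertiary bromide regioisomer can revert to the epoxide without touching C5.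

Step 12
Reactants: 17 (3R,5R)-5-bromo-3-[(1S,3S,4S)-3-bromo-4-chloro-4-methylcyclohexyl]-6-methylhept-1-yne-3,6-diol
Product: 18 (3R,5R)-5-bromo-3-[(1S,3S,4S)-3-bromo-4-chloro-4-methylcyclohexyl]-6,6-dimethyl-2-methylideneoxan-3-ol (target)
Conditions: [(JohnPhos)Au(NCMe)]SbF6 (3 mol%, silver-free), 4 Å MS, CH2Cl2, 0 °C → rt; Et3N quench, base-washed silica
Reagents that add atoms: none
Why: Gold(I)-catalysed intramolecular hydroalkoxylation, 6-exo-dig, in which the C6 hydroxyl adds in Markovnikov fashion to the π-activated internal alkyne carbon C2, helped by the quaternary C3 and C6 centres (Thorpe–Ingold effect), and since C3 bears no hydrogen the exocyclic enol ether cannot migrate into the ring and no stereocentre is formed or disturbed.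

Compound list
1 | (S)-(−)-limonene | C=C(C)[C@H]1CCC(C)=CC1 | starting material
2 | (4S)-limonene 1,2-oxide, cis/trans mixture (epoxide carbons undefined) | C=C(C)[C@H]1CCC2(C)OC2C1 | intermediate
3 | cis-(S)-limonene oxide, (1S,4S,6R)-1-methyl-4-(prop-1-en-2-yl)-7-oxabicyclo[4.1.0]heptane | C=C(C)[C@H]1CC[C@]2(C)O[C@@H]2C1 | intermediate
4 | (1R,2R,5S)-2-bromo-2-methyl-5-(prop-1-en-2-yl)cyclohexan-1-ol (Br and OH diaxial) | C=C(C)[C@H]1CC[C@@](C)(Br)[C@H](O)C1 | intermediate
5 | alkoxyiminium chloride of 4 (O-bound dimethyl(2-methylpropylidene)ammonium) | C=C(C)[C@H]1CC[C@@](C)(Br)[C@H](OC(C(C)C)=[N+](C)C)C1.[Cl-] | intermediate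
6 | bromonium chloride, Br+ bridging C4' and C5' on the upper face | C=C(C)[C@H]1CC[C@@]2(C)[Br+][C@H]2C1.[Cl-] | intermediate
7 | (1S,2S,4S)-2-bromo-1-chloro-1-methyl-4-(prop-1-en-2-yl)cyclohexane (Br and Cl diequatorial) | C=C(C)[C@H]1CC[C@](C)(Cl)[C@@H](Br)C1 | intermediate
8 | 2-[(1S,3S,4S)-3-bromo-4-chloro-4-methylcyclohexyl]prop-2-en-1-ol | C=C(CO)[C@H]1CC[C@](C)(Cl)[C@@H](Br)C1 | intermediate
9 | [(2R)-2-[(1S,3S,4S)-3-bromo-4-chloro-4-methylcyclohexyl]oxiran-2-yl]methanol | OC[C@@]1(CO1)[C@H]1CC[C@](C)(Cl)[C@@H](Br)C1 | intermediate
10 | 2-methylprop-1-en-1-ylmagnesium bromide (THF solution) | CC(C)=C[Mg]Br | starting material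
11 | (2R)-2-[(1S,3S,4S)-3-bromo-4-chloro-4-methylcyclohexyl]-5-methylhex-4-ene-1,2-diol | CC(C)=CC[C@](O)(CO)[C@H]1CC[C@](C)(Cl)[C@@H](Br)C1 | intermediate
12 | (2R)-2-[(1S,3S,4S)-3-bromo-4-chloro-4-methylcyclohexyl]-2-hydroxy-5-methylhex-4-enal | CC(C)=CC[C@](O)(C=O)[C@H]1CC[C@](C)(Cl)[C@@H](Br)C1 | intermediate
13 | dimethyl (1-diazo-2-oxopropyl)phosphonate | COP(=O)(OC)C(=[N+]=[N-])C(C)=O | starting material
14 | dimethyl (diazomethyl)phosphonate | COP(=O)(OC)C=[N+]=[N-] | intermediate
15 | (3R)-3-[(1S,3S,4S)-3-bromo-4-chloro-4-methylcyclohexyl]-6-methylhept-5-en-1-yn-3-ol | CC(C)=CC[C@](O)(C#C)[C@H]1CC[C@](C)(Cl)[C@@H](Br)C1 | intermediate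
16 | (2R)-2-[(1S,3S,4S)-3-bromo-4-chloro-4-methylcyclohexyl]-1-[(2S)-3,3-dimethyloxiran-2-yl]but-3-yn-2-ol | CC1(C)O[C@H]1C[C@](O)(C#C)[C@H]1CC[C@](C)(Cl)[C@@H](Br)C1 | intermediate
17 | (3R,5R)-5-bromo-3-[(1S,3S,4S)-3-bromo-4-chloro-4-methylcyclohexyl]-6-methylhept-1-yne-3,6-diol | CC(C)(O)[C@H](Br)C[C@](O)(C#C)[C@H]1CC[C@](C)(Cl)[C@@H](Br)C1 | intermediate
18 | (3R,5R)-5-bromo-3-[(1S,3S,4S)-3-bromo-4-chloro-4-methylcyclohexyl]-6,6-dimethyl-2-methylideneoxan-3-ol | C=C1OC(C)(C)[C@H](Br)C[C@@]1(O)[C@H]1CC[C@](C)(Cl)[C@@H](Br)C1 | target

Total step count: 12. Longest linear sequence: 12 steps, from 1 to 18.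

Steps most likely to fail

1. Step 4. Chloride may open the bromonium ion at C5' in the diaxial mode instead of at C4', or the ion may lose a proton.
The fallback runs from 4 back to 7 in two stages of known chemistry. Thionyl chloride–pyridine in CH2Cl2 replaces the hydroxyl group with retention, the classical result of bromine participation in trans-2-bromocyclohexanols. This gives the diaxial dihalide (1R,2R,4S)-1-bromo-2-chloro-1-methyl-4-(prop-1-en-2-yl)cyclohexane F1. That compound is then warmed in a polar, non-nucleophilic solvent (MeCN or nitromethane). There the known diaxial-to-diequatorial interchange of vicinal dihalides should move bromine across the upper face to C5' and chlorine across the lower face to C4', which is 7. The polar medium favours the more dipolar diequatorial isomer, and recovered dihalide would be recycled.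

2. Step 11. Bromide may enter at tertiary C6, or the C3 hydroxyl may open the activated epoxide in a 5-endo manner.
The fallback leaves from 15 and rejoins at 17. It replaces epoxide opening by Markovnikov bromohydration, whose regiochemistry (Br at C5, OH at C6) is intrinsic.
- TESOTf/2,6-lutidine masks the C3 hydroxyl to give the triethylsilyl ether of 15, F2.
- NBS in aqueous acetone at 0 °C gives the C5-epimeric bromohydrins, from which the (5R)-bromohydrin triethylsilyl ether F3 is separated by chromatography.
- HF·pyridine in THF removes the silyl group without closing the bromohydrin and gives 17.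
C5 would then be secured by separation instead of by reagent control.

3. Step 12. Slow attack of the hindered tertiary alcohol may let alkyne hydration or Meyer–Schuster rearrangement of the propargylic alcohol take over.
The fallback runs from 17 to 18 and accepts hydration on purpose. Gold(I)- or mercury(II)-catalysed Markovnikov hydration in wet dioxane gives the methyl ketone. This should rest as the cyclic hemiketal (3R,5R)-5-bromo-3-[(1S,3S,4S)-3-bromo-4-chloro-4-methylcyclohexyl]-2,6,6-trimethyloxane-2,3-diol F4. Trifluoroacetic anhydride–pyridine at 0 °C then esterifies the anomeric hydroxyl, which ionises and loses a methyl proton. Because C3 is quaternary, only the exocyclic enol ether 18 can form. Any C3 trifluoroacetate would be cleaved on bicarbonate–methanol work-up.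

Further compounds
F1 | step 4 | (1R,2R,4S)-1-bromo-2-chloro-1-methyl-4-(prop-1-en-2-yl)cyclohexane | C=C(C)[C@H]1CC[C@@](C)(Br)[C@H](Cl)C1
F2 | step 11 | triethylsilyl ether of 15 | CC(C)=CC[C@](O[Si](CC)(CC)CC)(C#C)[C@H]1CC[C@](C)(Cl)[C@@H](Br)C1
F3 | step 11 | (5R)-bromohydrin triethylsilyl ether (C3-O-TES derivative of 17) | CC(C)(O)[C@H](Br)C[C@](O[Si](CC)(CC)CC)(C#C)[C@H]1CC[C@](C)(Cl)[C@@H](Br)C1
F4 | step 12 | (3R,5R)-5-bromo-3-[(1S,3S,4S)-3-bromo-4-chloro-4-methylcyclohexyl]-2,6,6-trimethyloxane-2,3-diol (anomeric mixture) | CC1(O)OC(C)(C)[C@H](Br)C[C@@]1(O)[C@H]1CC[C@](C)(Cl)[C@@H](Br)C1
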